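In a one-step world each partner takes one substrate, so the flask's 0.240 mM of partner would consume 60.0% of the two substrates charged.

common to all: left-handed substrate 0.20 mM; right-handed substrate 0.20 mM
- green: partner 0.12 mM; run made earlier
- red: partner 0.48 mM; run made earlier
- flask: partner 0.240 mM; time 6.0 min

| run | time / min | left-handed substrate / % | right-handed substrate / % | left-handed product / % |
|---|---|---|---|---|
| green | 0.500 | 37 | 46 | 10 |
| green | 1.50 | 39 | 47 | 10 |
| green | 3.00 | 38 | 47 | 10 |
| green | 4.00 | 38 | 47 | 9 |
| green | 6.00 | 42 | 46 | 10 |
| red | 0.500 | 31 | 42 | 20 |
| red | 0.833 | 27 | 40 | 23 |
| red | 1.50 | 27 | 43 | 24 |
| red | 3.00 | 28 | 40 | 23 |
| red | 6.00 | 26 | 39 | 22 |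

(each reading ± 1.5 percentage points)

- partner is single-handed; left-handed substrate and right-handed substrate are mirror images of each other, charged as a racemate, each of them at the stated concentration
- on the list of suspects stand: partner -> decomposed reagent; partner + left-handed substrate -> left-handed product; partner + right-handed substrate -> right-handed product; 2 partner -> self-condensation product
- an excess is the difference of the two amounts in percent of their sum
- an excess is below zero if the other one leads
- the handed part of partner does not stay in what it makes, so the products of the two hands are mirror images too

- part of the left-handed substrate and right-handed substrate charged together that has reacted at 6.0 min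
- excess of left-handed product over right-handed product in the product at 6.0 min
- excess of right-handed substrate over left-handed substrate among what is left of the two at 6.0 min

Minutes. The chair opened on that sum. The first speaker objected from the runs: green, level throughout, has reacted 14.6% against 30.0% by the sum, and red, level from 0.833 min, 32.5% against 120%. She proposed asking for the end state through the capture share, product made per partner charged: 48.7% in green, lower in red at 27.1%.

The second speaker argued that, at a given substrate concentration, decomposition competes with substrate at a ratio free of c(partner), while the ratio for self-condensation grows with c(partner). He therefore ran the reciprocal of the share straight in c(partner), with intercept 1.51 and slope 4.55 /mM. For the flask this gives 38.5% as capture share, product made per partner charged, so c is 23.1%.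

The third speaker read the hands from red: left-handed product 23.0% of 32.5% reacted gives eP 41.5%. Each product takes its own substrate, so the two differences are equal and eS is 12.5%. The meeting committed to these.

The forecast reads 22%, 45% and 12.5%, lower on c and higher on eP than the meeting, holding that “Both losses seem to operate.”

The flask gives c 21.9%, eP 41.3%, eS 11.6%.

    partner → decomposed reagent (k = 0.0369 /s)
    partner + left-handed substrate → left-handed product (k = 189 /M/s)
    partner + right-handed substrate → right-handed product (k = 70.3 /M/s)
    2 partner → self-condensation product (k = 199 /M/s)

In the flask, partner fed its steps together and stood at 2.79% of its charge by 0.600 min, with left-handed product already 14.9%. At 6.00 min partner, the limiting reagent, stood at 0% of its charge, left-handed substrate at 34.5% and right-handed substrate at 43.6%. The capture share came to 36.5% against the line's 38.5%. For a neighbour flask charged with 0.096 mM of partner, the line gives 51.4%, hence c 12.3%, and that flask gave 11.3%.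

(The runs are simulated from invented constants; the scatter is artificial.)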